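The west run, with 2.2 M of coupling partner, has 45.7% of left-handed product at 1.00 min beside 3.0% of right-handed product. By 2.00 min the left-handed product reads 51.1% and stays near that reading, while the right-handed product climbs to 37.5% at 8.00 min. The west run held 19 mM of precatalyst and 10 mM of impurity, as your flask does.

all flasks: precatalyst 19 mM; impurity 10 mM

| flask | left-handed substrate | right-handed substrate | coupling partner | remark | time |
|---|---|---|---|---|---|
| south-west | 0.37 M | 0.37 M | 0.56 M | run made earlier |  |
| west | 0.37 M | 0.37 M | 2.2 M | run made earlier |  |
| south | 0.74 M | 0.74 M | 1.11 M | run made earlier |  |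
| flask | 0.37 M | 0.37 M | 1.11 M |  | 6.0 min |

| run | time / min | left-handed product / % | right-handed product / % | left-handed substrate / % |
|---|---|---|---|---|
| south-west | 1.00 | 9.1 | 0 | 41.6 |
| south-west | 2.00 | 21.4 | 2.5 | 28.6 |
| south-west | 3.00 | 28.5 | 1.3 | 17.9 |
| south-west | 4.00 | 38.8 | 0.7 | 13.8 |
| south-west | 5.00 | 44.4 | 0.6 | 6.8 |
| south-west | 6.00 | 46.1 | 0.9 | 1.5 |
| south-west | 8.00 | 49.8 | 4.5 | 0 |
| west | 0.417 | 22.3 | 0 | 27.8 |
| west | 1.00 | 45.7 | 3.0 | 4.5 |
| west | 2.00 | 51.1 | 7.4 | 0 |
| west | 3.00 | 49.7 | 14.8 | 1.0 |
| west | 4.00 | 48.5 | 20.2 | 0.6 |
| west | 6.00 | 51.0 | 31.0 | 0 |
| west | 8.00 | 50.9 | 37.5 | 0 |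
| south | 0.500 | 5.8 | 0 | 43.3 |
| south | 1.00 | 16.8 | 0 | 35.8 |
| south | 2.00 | 32.4 | 0 | 19.3 |
| south | 4.00 | 47.7 | 2.4 | 2.1 |
| south | 8.00 | 48.0 | 4.4 | 0 |

(standard deviation of a reading: 1 percentage point)

- free catalyst is single-handed; left-handed substrate and right-handed substrate are mirror images of each other, charged as a racemate, each of them at the stated concentration
- the analysis behind the earlier runs scatters by 1 percentage point, standard deviation
- candidate steps: coupling partner + precatalyst -> free catalyst + spent reagent; free catalyst + left-handed substrate <-> catalyst intermediate A; free catalyst + right-handed substrate <-> catalyst intermediate B; free catalyst + impurity -> spent catalyst; coupling partner + catalyst intermediate A -> free catalyst + left-handed product; coupling partner + catalyst intermediate B -> free catalyst + right-handed product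
- an excess is the difference of the two amounts in percent of their sum
- an excess is below zero if the other one leads

- excess of left-handed product over right-handed product in the product at 8.0 s
- excess of left-handed product over right-handed product in the product at 6.0 min
- part of the left-handed substrate and right-handed substrate charged together that has reacted at 6.0 min

Take the excess scale from its two ends. A catalyst blind to handedness, the symmetric case, is the zero of the scale. A perfect catalyst gives 100 and stops when the left-handed substrate is gone. Your flask is a kinetic resolution between these ends, and its place at a given time depends on how much right-handed turnover follows, which scales with the catalyst still working.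

That amount has two extreme versions as well. If the impurity catches nothing, the working catalyst is the full 19 mM. If it takes one catalyst per impurity through its whole charge, you are left with the working catalyst w, precatalyst charged minus impurity charged, 9.00 mM, counted over every form in the round. The impurity step runs one way while substrate binding reverses, so I commit to the lower end. This gives w, not an excess; the excess figures are the forecast's.

The forecast gives 97% at 8.0 s, reasoning that the left-handed substrate holds the catalyst against weak binding of the right-handed substrate, a “selectivity of at least 30”. For 6.0 min it gives 60% and 62.5% reacted, with the right-handed substrate reacting mainly after the left-handed substrate.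

    coupling partner + precatalyst → free catalyst + spent reagent (k = 0.0190 M⁻¹ s⁻¹)
    free catalyst + left-handed substrate ⇌ catalyst intermediate A (K = 72.0 M⁻¹, k = 65.0 M⁻¹ s⁻¹)
    free catalyst + right-handed substrate ⇌ catalyst intermediate B (K = 4.70 M⁻¹, k = 13.0 M⁻¹ s⁻¹)
    free catalyst + impurity → spent catalyst (k = 50.0 M⁻¹ s⁻¹)
    coupling partner + catalyst intermediate A → free catalyst + left-handed product (k = 0.780 M⁻¹ s⁻¹)
    coupling partner + catalyst intermediate B → free catalyst + right-handed product (k = 0.100 M⁻¹ s⁻¹)

The flask gives 96.7%, 61.6% and 62.6%, all within the forecast's tolerance. At 6.0 min it is a resolution on its way towards zero, with left-handed substrate at 0% and right-handed product at 11.9%. Spent catalyst stands at 52.6% of the catalyst charged, with impurity at 0%. So w puts 47.4% outside spent catalyst, against free catalyst 20.6%, catalyst intermediate B 26.2% and precatalyst 0.557%.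

In the neighbour flask with 0.0047 M of precatalyst, w comes to −5.30 mM, below zero. The impurity there should outlast the catalyst and keep 53.0% of its charge. Computed for that neighbour flask at 6.0 min: impurity 53%, spent catalyst 99.5%, excess 96.4%, reacted 16.4%.

The runs stem from a simulated flask with made-up constants; the scatter is artificial.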